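**Strategy**

The piperazine (N1, C2 bearing the ring A benzyl, C3, N4, C5 bearing the ring B benzyl, C6) is closed last at C2–C3. The precursor is an L-tyrosinol-derived azide whose Boc nitrogen carries a CH2SnBu3 group (future N4–C3) and whose preformed ring A–O–ring B diaryl ether ends in an arylacetaldehyde (future C2). One operation condenses azide and aldehyde to the 14-membered N1=C2 imine and joins C3 to C2 by copper-mediated radical cyclization, closing macrocycle and piperazine and setting C2. It exploits the diaryl ether strap between ring A and ring B, which spans C2 and C5 and tolerates only the cis-2,5 ring. The guanine is then annulated onto a ring A salicylaldehyde.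

Key step: step 6

Remarks on the chemistry: ring A is the phenol ring (C1 bears the guanine, C2 the OH, C3 the ether oxygen, C5 the CH2), ring B the para-phenylene; piperazine locants as defined above. Compound 16 is used as its commercial sulfate and listed as the free base. Compound 13 is present in the flask as its hydrobromide and listed as the free base.

**Route**

Step 1
Reactants: 1 N-Boc-L-tyrosinol; 2 5-bromo-2-methoxyphenylboronic acid
Product: 3 tert-butyl (S)-[1-[4-(5-bromo-2-methoxyphenoxy)phenyl]-3-hydroxypropan-2-yl]carbamate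
Conditions: 2 (2.5 equiv), Cu(OAc)2 (1 equiv), pyridine (5 equiv), 4 Å MS, CH2Cl2, O2 balloon, rt
Reagents that add atoms: none
Why: Chan–Lam–Evans oxidative O-arylation, in which the phenol couples with the arylboronic acid through an aryl copper phenoxide far faster than the primary alcohol or the carbamate N–H, and the room-temperature conditions leave the tyrosinol stereocenter untouched.

Step 2
Reactants: 3 aryl bromide
Product: 4 tert-butyl (S)-[1-[4-(5-allyl-2-methoxyphenoxy)phenyl]-3-hydroxypropan-2-yl]carbamate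
Conditions: allylSnBu3 (1.5 equiv), Pd(PPh3)4 (5 mol%), LiCl, DMF, 90 °C
Reagents that add atoms: allyltributylstannane C=CC[Sn](CCCC)(CCCC)CCCC
Why: Stille cross-coupling of the aryl bromide installs the allyl group that later delivers the C2 aldehyde by oxidative cleavage; alcohol and carbamate are inert to zerovalent palladium.

Step 3
Reactants: 4 allyl arene alcohol
Product: 6 tert-butyl (S)-[1-azido-3-[4-(5-allyl-2-methoxyphenoxy)phenyl]propan-2-yl]carbamate, via mesylate 5 (not isolated)
Conditions: MsCl, Et3N, CH2Cl2, 0 °C; evaporate; NaN3, DMF, 60 °C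
Reagents that add atoms: sodium azide [Na+].[N-]=[N+]=[N-]
Why: Mesylation of the only alcohol and SN2 displacement by azide at the primary carbon introduce the future N1 without touching the stereocenter.

Step 4
Reactants: 6 azido carbamate
Product: 7 tert-butyl (S)-[1-azido-3-[4-(5-allyl-2-methoxyphenoxy)phenyl]propan-2-yl][(tributylstannyl)methyl]carbamate
Conditions: NaH (1.2 equiv), DMF, 0 °C; Bu3SnCH2I (1.3 equiv), 0 °C to rt
Reagents that add atoms: tributyl(iodomethyl)stannane CCCC[Sn](CCCC)(CCCC)CI
Why: N-alkylation of the sodium carbamate (SN2 at the iodomethyl carbon) installs the CH2SnBu3 group that becomes C3, the usual way to make N-Boc stannyl amine (SnAP) reagents; azide, allyl group and aryl ethers are inert to NaH at this temperature.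

Step 5
Reactants: 7 stannylmethyl carbamate
Product: 9 tert-butyl (S)-[1-azido-3-[4-[2-methoxy-5-(2-oxoethyl)phenoxy]phenyl]propan-2-yl][(tributylstannyl)methyl]carbamate, via vicinal diol 8 (not isolated)
Conditions: OsO4 (2 mol%), NaIO4 (4 equiv), 2,6-lutidine, dioxane/H2O 3:1, rt; used crude
Reagents that add atoms: osmium tetroxide O=[Os](=O)(=O)=O (catalytic oxygen carrier); sodium periodate [Na+].[O-]I(=O)(=O)=O (terminal oxygen source)
Why: Lemieux–Johnson oxidation, in which catalytic dihydroxylation of the terminal alkene and periodate cleavage of diol 8 should give the arylacetaldehyde, 2,6-lutidine suppressing over-oxidation, while azide, carbamate and the tetraalkylstannane are not attacked.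

Step 6
Reactants: 9 azido aldehyde
Product: 12 N4-Boc O-methylpiperazinomycin [(2S,5S)-piperazine bridged from the C2 CH2 through ring A C5/C3, the ether oxygen and ring B to the C5 CH2; OMe on ring A C2; N1–H free], via iminophosphorane 10 (not isolated), via macrocyclic imine 11 (not isolated)
Conditions: polystyrene-bound PPh3 (3 equiv), 4 Å MS, CH2Cl2 (0.002 M), 40 °C; filter, concentrate to 0.02 M; Cu(OTf)2 (1.2 equiv), 2,6-lutidine (1.2 equiv), HFIP/CH2Cl2 1:4, rt
Reagents that add atoms: none
Why: Staudinger reaction of the azide gives iminophosphorane 10, whose intramolecular aza-Wittig reaction with the arylacetaldehyde closes the 14-membered ring as the N1=C2 aldimine 11 (closure by C=N condensation, with site isolation on the resin and high dilution working against oligomers). Cu(OTf)2 then oxidizes the C–Sn bond of the N4–CH2SnBu3 arm to a nucleophilic α-amino radical at C3, which adds to the copper-bound imine carbon C2 in a 6-endo-trig radical cyclization that closes the piperazine; the resulting aminyl radical is reduced and protonated by HFIP, which returns divalent copper. The closest known reaction type is the stannyl amine protocol (SnAP) synthesis of N-Boc piperazines from aldehydes, here run on an imine made by aza-Wittig macrocyclization. The new stereocenter C2 is controlled by the existing C5 stereocenter (from L-tyrosinol) through the ring A–O–ring B strap: C3 can reach only the imine face that leaves both benzylic CH2 groups on the same side of the new ring, and allylic 1,3-strain with the N4-Boc group holds the C5 benzyl pseudo-axial as this closure requires, so the (2S,5S) isomer is expected. The step needs monomeric ring closure, 6-endo regiochemistry and cis selectivity, secured respectively by dilution, by the polarity match between the α-amino radical and the imine carbon, and by the diaryl ether bridge, which cannot span a trans-2,5-piperazine.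

Step 7
Reactants: 12 N4-Boc O-methylpiperazinomycin
Product: 14 N1,N4-di-Boc-piperazinomycin (free phenol on ring A C2), via piperazinomycin 13 (not isolated)
Conditions: BBr3 (6 equiv), CH2Cl2, −78 to 0 °C; MeOH quench, evaporate; Boc2O (2.2 equiv), Et3N, MeOH, 0 °C to rt
Reagents that add atoms: di-tert-butyl dicarbonate CC(C)(C)OC(=O)OC(=O)OC(C)(C)C
Why: BBr3 cleaves the aryl methyl ether (Lewis acid demethylation, which also removes the Boc group and spares the diaryl ether), and Boc2O then acylates both secondary amines in preference to the hindered phenol, masking the NH groups for the formylation.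

Step 8
Reactants: 14 N1,N4-di-Boc-piperazinomycin
Product: 15 N1,N4-di-Boc-piperazinomycin carrying CHO on ring A C1 (salicylaldehyde)
Conditions: MgCl2 (2 equiv), Et3N (4 equiv), (CH2O)n (6 equiv), MeCN, 80 °C; dilute HCl work-up
Reagents that add atoms: formaldehyde (from paraformaldehyde) C=O
Why: Casnati–Skattebøl ortho-formylation, in which the magnesium phenoxide directs formaldehyde to the only free ortho position (ring A C1) and a second formaldehyde oxidizes the benzylic alkoxide by hydride transfer, the carbamates preventing Mannich reactions at the piperazine nitrogens.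

Step 9
Reactants: 15 salicylaldehyde; 16 2,5,6-triaminopyrimidin-4(3H)-one
Product: 18 N1,N4-di-Boc-guanipiperazine A, via Schiff base 17 (not isolated)
Conditions: 16 (as sulfate, 1.5 equiv), NaOAc (3 equiv), DMSO, 60 °C; then open to air, 100 °C
Reagents that add atoms: none
Why: Traube-type purine annulation, in which the most nucleophilic 5-amino group of 16 condenses with the aldehyde to Schiff base 17, the 6-amino group adds to the imine carbon and aerobic dehydrogenation of the imidazoline should give the imidazole ring of the 8-arylguanine.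

Step 10
Reactants: 18 N1,N4-di-Boc-guanipiperazine A
Product: 19 guanipiperazine A
Conditions: TFA/CH2Cl2 1:1, rt; aqueous NH3 to pH 8–9
Reagents that add atoms: none
Why: Acidolysis of the two tert-butyl carbamates frees N1 and N4 without affecting the guanine, the phenol, the diaryl ether or either stereocenter.

**Compound list**

1 | N-Boc-L-tyrosinol, tert-butyl (S)-[1-hydroxy-3-(4-hydroxyphenyl)propan-2-yl]carbamate | CC(C)(C)OC(=O)N[C@@H](Cc1ccc(O)cc1)CO | starting material
2 | 5-bromo-2-methoxyphenylboronic acid | COc1ccc(Br)cc1B(O)O | starting material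
3 | tert-butyl (S)-[1-[4-(5-bromo-2-methoxyphenoxy)phenyl]-3-hydroxypropan-2-yl]carbamate | CC(C)(C)OC(=O)N[C@@H](Cc1ccc(Oc2cc(Br)ccc2OC)cc1)CO | intermediate
4 | tert-butyl (S)-[1-[4-(5-allyl-2-methoxyphenoxy)phenyl]-3-hydroxypropan-2-yl]carbamate | CC(C)(C)OC(=O)N[C@@H](Cc1ccc(Oc2cc(CC=C)ccc2OC)cc1)CO | intermediate
5 | (S)-primary methanesulfonate of 4 | CC(C)(C)OC(=O)N[C@@H](Cc1ccc(Oc2cc(CC=C)ccc2OC)cc1)COS(C)(=O)=O | intermediate (not isolated)
6 | tert-butyl (S)-[1-azido-3-[4-(5-allyl-2-methoxyphenoxy)phenyl]propan-2-yl]carbamate | CC(C)(C)OC(=O)N[C@@H](Cc1ccc(Oc2cc(CC=C)ccc2OC)cc1)CN=[N+]=[N-] | intermediate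
7 | tert-butyl (S)-[1-azido-3-[4-(5-allyl-2-methoxyphenoxy)phenyl]propan-2-yl][(tributylstannyl)methyl]carbamate | CC(C)(C)OC(=O)N(C[Sn](CCCC)(CCCC)CCCC)[C@@H](Cc1ccc(Oc2cc(CC=C)ccc2OC)cc1)CN=[N+]=[N-] | intermediate
8 | vicinal diol from 7 (2,3-dihydroxypropyl on ring A, both carbinol epimers) | CC(C)(C)OC(=O)N(C[Sn](CCCC)(CCCC)CCCC)[C@@H](Cc1ccc(Oc2cc(CC(O)CO)ccc2OC)cc1)CN=[N+]=[N-] | intermediate (not isolated)
9 | tert-butyl (S)-[1-azido-3-[4-[2-methoxy-5-(2-oxoethyl)phenoxy]phenyl]propan-2-yl][(tributylstannyl)methyl]carbamate | CC(C)(C)OC(=O)N(C[Sn](CCCC)(CCCC)CCCC)[C@@H](Cc1ccc(Oc2cc(CC=O)ccc2OC)cc1)CN=[N+]=[N-] | intermediate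
10 | iminophosphorane of 9 (N=PPh3 in place of N3; drawn with soluble PPh3, one phenyl being the resin link) | CC(C)(C)OC(=O)N(C[Sn](CCCC)(CCCC)CCCC)[C@@H](Cc1ccc(Oc2cc(CC=O)ccc2OC)cc1)CN=P(c1ccccc1)(c1ccccc1)c1ccccc1 | intermediate (not isolated)
11 | 14-membered macrocyclic N1=C2 aldimine, (S) at C5, with N4(Boc)CH2SnBu3 on C5 | COc1ccc2cc1Oc1ccc(cc1)C[C@@H](CN=CC2)N(C[Sn](CCCC)(CCCC)CCCC)C(=O)OC(C)(C)C | intermediate (not isolated)
12 | N4-Boc O-methylpiperazinomycin, (2S,5S) | COc1ccc2cc1Oc1ccc(cc1)C[C@H]1CN[C@H](CN1C(=O)OC(C)(C)C)C2 | intermediate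
13 | piperazinomycin, (2S,5S), as hydrobromide in the flask | Oc1ccc2cc1Oc1ccc(cc1)C[C@H]1CN[C@H](CN1)C2 | intermediate (not isolated)
14 | N1,N4-di-Boc-piperazinomycin, (2S,5S) | Oc1ccc2cc1Oc1ccc(cc1)C[C@H]1CN(C(=O)OC(C)(C)C)[C@H](CN1C(=O)OC(C)(C)C)C2 | intermediate
15 | N1,N4-di-Boc-piperazinomycin with CHO on ring A C1, (2S,5S) | O=Cc1cc2cc(c1O)Oc1ccc(cc1)C[C@H]1CN(C(=O)OC(C)(C)C)[C@H](CN1C(=O)OC(C)(C)C)C2 | intermediate
16 | 2,5,6-triaminopyrimidin-4(3H)-one | Nc1nc(N)c(N)c(=O)[nH]1 | starting material
17 | Schiff base of 15 with the 5-amino group of 16 | Nc1nc(N)c(N=Cc2cc3cc(c2O)Oc2ccc(cc2)C[C@H]2CN(C(=O)OC(C)(C)C)[C@H](CN2C(=O)OC(C)(C)C)C3)c(=O)[nH]1 | intermediate (not isolated)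
18 | N1,N4-di-Boc-guanipiperazine A | Nc1nc2nc(-c3cc4cc(c3O)Oc3ccc(cc3)C[C@H]3CN(C(=O)OC(C)(C)C)[C@H](CN3C(=O)OC(C)(C)C)C4)[nH]c2c(=O)[nH]1 | intermediate
19 | guanipiperazine A | Nc1nc2nc(-c3cc4cc(c3O)Oc3ccc(cc3)C[C@H]3CN[C@H](CN3)C4)[nH]c2c(=O)[nH]1 | target

**Count and risks**

Total steps: 10. Longest linear sequence: 10 steps (from 1).

Steps most likely to fail:

1. Step 6. Strain in the aza-Wittig ring closure may divert the iminophosphorane into intermolecular condensation (oligomeric imines), or the arylacetaldimine may tautomerize to its enamine before the radical closure. Fallback (sets out from 1, returns at 14): the same C2–C3 radical closure is run intermolecularly before the strap exists, and the 14-membered ring is then closed at the diaryl ether. Phenol 1 is allylated (allyl bromide, K2CO3, acetone) to the allyl ether F1. Mesylation gives the mesylate F2, which NaN3 converts into the azide F3. NaH and Bu3SnCH2I give the stannylmethyl carbamate F4, and Staudinger reduction (PPh3, THF/H2O) gives the primary amine F5. Condensation (4 Å MS, CH2Cl2) with (3-bromo-4-methoxyphenyl)acetaldehyde F6, made by Dess–Martin oxidation of commercial 2-(3-bromo-4-methoxyphenyl)ethanol, gives the acyclic imine F7. Cu(OTf)2 and 2,6-lutidine in HFIP/CH2Cl2 cyclize it to the piperazine, from which the cis-(2S,5S) isomer F8 would be separated from any trans isomer. Boc2O gives the di-Boc compound F9, Pd(PPh3)4 and morpholine remove the allyl group to give the phenol F10, and intramolecular Ullmann etherification (CuI, N,N-dimethylglycine, Cs2CO3, dioxane, 0.002 M, 100 °C) closes the ring to the di-Boc methyl ether F11. The conditions of step 7 convert F11 into 14.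

2. Step 9. Aerobic dehydrogenation may stall at the Schiff base, and the electron-rich triaminopyrimidinone may degrade oxidatively in the heterogeneous mixture. Fallback (sets out from 15, returns at 18): a non-oxidative acylation and cyclodehydration sequence. Pinnick oxidation (NaClO2, NaH2PO4, 2-methyl-2-butene, tBuOH/H2O) gives the salicylic acid F12. Coupling with the 5-amino group of 16 (EDC·HCl, HOBt, iPr2NEt, DMF) gives the amide F13. Heating in 1 M aqueous NaOH at 80 °C closes the imidazole ring by loss of water to give 18.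

3. Step 4. Alkylation of the hindered secondary carbamate anion by the bulky stannyl iodide may be slow, giving time for base-induced migration of the allyl double bond into conjugation and for decomposition of the iodide. Fallback (sets out from 6, returns at 7): the order of alkylation and carbamate formation is reversed. TFA/CH2Cl2 removes the Boc group to give the primary amine F14. Mono-alkylation with Bu3SnCH2I (1.0 equiv, K2CO3, MeCN, rt) gives the secondary stannylmethyl amine F15. Boc2O and Et3N then give 7.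

**Further compounds**

F1 | step 6 | tert-butyl (S)-[1-[4-(allyloxy)phenyl]-3-hydroxypropan-2-yl]carbamate | CC(C)(C)OC(=O)N[C@@H](Cc1ccc(OCC=C)cc1)CO
F2 | step 6 | (S)-primary methanesulfonate of F1 | CC(C)(C)OC(=O)N[C@@H](Cc1ccc(OCC=C)cc1)COS(C)(=O)=O
F3 | step 6 | tert-butyl (S)-[1-[4-(allyloxy)phenyl]-3-azidopropan-2-yl]carbamate | CC(C)(C)OC(=O)N[C@@H](Cc1ccc(OCC=C)cc1)CN=[N+]=[N-]
F4 | step 6 | tert-butyl (S)-[1-[4-(allyloxy)phenyl]-3-azidopropan-2-yl][(tributylstannyl)methyl]carbamate | CC(C)(C)OC(=O)N(C[Sn](CCCC)(CCCC)CCCC)[C@@H](Cc1ccc(OCC=C)cc1)CN=[N+]=[N-]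
F5 | step 6 | tert-butyl (S)-[1-[4-(allyloxy)phenyl]-3-aminopropan-2-yl][(tributylstannyl)methyl]carbamate | CC(C)(C)OC(=O)N(C[Sn](CCCC)(CCCC)CCCC)[C@@H](Cc1ccc(OCC=C)cc1)CN
F6 | step 6 | (3-bromo-4-methoxyphenyl)acetaldehyde | COc1ccc(CC=O)cc1Br
F7 | step 6 | acyclic aldimine from F5 and F6 | CC(C)(C)OC(=O)N(C[Sn](CCCC)(CCCC)CCCC)[C@@H](Cc1ccc(OCC=C)cc1)CN=CCc1ccc(OC)c(Br)c1
F8 | step 6 | N4-Boc (2S,5S)-2-(3-bromo-4-methoxybenzyl)-5-[4-(allyloxy)benzyl]piperazine | C=CCOc1ccc(cc1)C[C@H]1CN[C@H](CN1C(=O)OC(C)(C)C)Cc1ccc(OC)c(Br)c1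
F9 | step 6 | N1,N4-di-Boc (2S,5S)-2-(3-bromo-4-methoxybenzyl)-5-[4-(allyloxy)benzyl]piperazine | C=CCOc1ccc(cc1)C[C@H]1CN(C(=O)OC(C)(C)C)[C@H](CN1C(=O)OC(C)(C)C)Cc1ccc(OC)c(Br)c1
F10 | step 6 | N1,N4-di-Boc (2S,5S)-2-(3-bromo-4-methoxybenzyl)-5-(4-hydroxybenzyl)piperazine | Oc1ccc(cc1)C[C@H]1CN(C(=O)OC(C)(C)C)[C@H](CN1C(=O)OC(C)(C)C)Cc1ccc(OC)c(Br)c1
F11 | step 6 | N1,N4-di-Boc O-methylpiperazinomycin, (2S,5S) | COc1ccc2cc1Oc1ccc(cc1)C[C@H]1CN(C(=O)OC(C)(C)C)[C@H](CN1C(=O)OC(C)(C)C)C2
F12 | step 9 | N1,N4-di-Boc-piperazinomycin with CO2H on ring A C1 | O=C(O)c1cc2cc(c1O)Oc1ccc(cc1)C[C@H]1CN(C(=O)OC(C)(C)C)[C@H](CN1C(=O)OC(C)(C)C)C2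
F13 | step 9 | 5-N-aroyl amide of 16 with F12 | Nc1nc(N)c(NC(=O)c2cc3cc(c2O)Oc2ccc(cc2)C[C@H]2CN(C(=O)OC(C)(C)C)[C@H](CN2C(=O)OC(C)(C)C)C3)c(=O)[nH]1
F14 | step 4 | (S)-1-azido-3-[4-(5-allyl-2-methoxyphenoxy)phenyl]propan-2-amine | N[C@@H](Cc1ccc(Oc2cc(CC=C)ccc2OC)cc1)CN=[N+]=[N-]
F15 | step 4 | (S)-1-azido-3-[4-(5-allyl-2-methoxyphenoxy)phenyl]-N-[(tributylstannyl)methyl]propan-2-amine | CCCC[Sn](CCCC)(CCCC)CN[C@@H](Cc1ccc(Oc2cc(CC=C)ccc2OC)cc1)CN=[N+]=[N-]
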